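(The numbers in the tables come from a simulation on assumed constants, and the scatter is random.)

Late in both earlier runs, what is not yet Q is still falling nearly exponentially, so I read them for a single number.

| setting | north-west | south-east | flask |
|---|---|---|---|
| G | 0.020 M | 0.020 M | 0.020 M |
| E | 0.70 mM | 1.1 mM | 0.50 mM |
| remark | run made earlier | run made earlier |  |
| time |  |  | 3.0 min |

- north-west (time / s: L / %, Q / %): 20.0: 21.8, 16.5; 40.0: 18.6, 30.8; 50.0: 16.9, 37.6; 80.0: 13.1, 52.8; 90.0: 11.7, 56.6; 120: 8.2, 67.6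
- south-east (time / s: L / %, Q / %): 20.0: 20.9, 18.7; 40.0: 17.0, 36.2; 50.0: 15.5, 42.7; 80.0: 11.6, 59.1; 90.0: 9.8, 63.6; 120: 6.4, 74.0

(scatter of a reading: 0.3 percentage points)



- ratio of L to Q at 0.20 s
- ratio of L to Q at 3.0 min

1. I treat that fall as exp(−kt), with k a pseudo-first-order constant. The readings at 120 s give 0.00939 s⁻¹ at cE = 0.70 mM and 0.0112 s⁻¹ at 1.1 mM, an apparent order in E of 0.395.

2. Carrying k to the flask's cE = 0.50 mM and multiplying by 3.0 min gives 1.48. This is the count of lifetimes passed, the drain number N.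

3. At 50.0 s, L is 0.271 of what is not Q in the north-west run and 0.271 in the south-east run. I freeze this share s, so L/Q = s/(exp(N) − 1), which for the flask is 0.0799 at 3.0 min.

4. Is one number enough? At 0.20 s the same formula gives 165 for the flask, but the readings in the two runs begin at 20.0 s, later than that, so they do not test s so early.

The forecast says 180 at 0.20 s and 0.06 at 3.0 min, noting that “L/remainder sags late”; my ratio at 3.0 min is higher than that.

The flask gives 164 at 0.20 s and 0.0811 at 3.0 min.

    G + E ⇌ E + L (K = 0.370, k = 345 M⁻¹ s⁻¹)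
    G ⇌ J (K = 0.0820, k = 0.0319 s⁻¹)
    E + J → E + Q (k = 666 M⁻¹ s⁻¹)
    2 E ⇌ D (K = 809 M⁻¹, k = 475 M⁻¹ s⁻¹)

With cE = 3.0 × 10⁻⁴ M, the neighbouring flask has N = 1.21, so I reckon Q at 70.2% and L/Q at 0.115. That neighbour holds Q at 66.8% and L/Q at 0.131.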